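## Retrosynthetic overview

1. The strategy rests on ring D, a benzoic acid with CO2H at C1, OH at C2, OMe at C4 and the arylethyl chain at C6. C1 and C6 map onto an alkynoate and C2–C5, with both oxygens, map onto a 1,1,3-trioxygenated butadiene. Ring D is therefore cut at C1–C2 and C5–C6 ([4+2] cycloaddition, then aromatisation).
2. The dienophile is a 5-arylpent-2-ynoate made from a 3-arylpropanal by Corey–Fuchs homologation. It is carried as the benzyl ester, so one final hydrogenolysis frees the acid and the ring A phenol. This avoids basic hydrolysis of a hindered salicylate that decarboxylates easily.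
3. The ring B–O–ring C diaryl ether is cut by Ullmann coupling into methyl phloretate (ring C with its C3 chain) and a bromo bibenzyl (rings A and B).
4. The A–B ethylene bridge comes from Horner–Wadsworth–Emmons olefination followed by diimide reduction.
5. Rings A, B and C are bought as arenes. Ring D is the only ring formed, and it is formed last.

Key step: step 9

Remark: the target has no stereocentre and no alkene. Diene 14 is drawn without geometry at its ketene acetal double bond because that carbon becomes aromatic C2. Adduct 15 is racemic, and its one stereocentre is lost on aromatisation.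

## Route

Step 1
Reactants: 1 4-(benzyloxy)benzyl chloride
Product: 2 diethyl [4-(benzyloxy)benzyl]phosphonate
Conditions: P(OEt)3 (neat, excess), 140 °C; excess phosphite removed in vacuo
Reagents that add atoms: triethyl phosphite, CCOP(OCC)OCC
Why: Michaelis–Arbuzov reaction, in which the activated 4-alkoxybenzyl chloride alkylates phosphorus and chloride then dealkylates the phosphonium salt, the volatile chloroethane leaving the melt.

Step 2
Reactants: 2 diethyl [4-(benzyloxy)benzyl]phosphonate; 3 3-bromo-5-methoxybenzaldehyde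
Product: 4 (E)-1-[2-(4-benzyloxyphenyl)ethenyl]-3-bromo-5-methoxybenzene
Conditions: KOtBu, THF, 0 °C to rt
Reagents that add atoms: none
Why: Horner–Wadsworth–Emmons olefination of a non-enolisable aryl aldehyde with a benzylic phosphonate anion should give the (E)-stilbene, and the geometry does not matter because the double bond is saturated in the next step.

Step 3
Reactants: 4 (E)-1-[2-(4-benzyloxyphenyl)ethenyl]-3-bromo-5-methoxybenzene
Product: 5 1-[2-(4-benzyloxyphenyl)ethyl]-3-bromo-5-methoxybenzene (bromo bibenzyl, rings A and B)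
Conditions: TsNHNH2 (excess), NaOAc, THF/H2O, reflux
Reagents that add atoms: none
Why: Diimide reduction, in which HN=NH made in the flask delivers two hydrogens in a concerted way to the non-polar C=C only, so the aryl bromide and the benzyl ether, both at risk under Pd-catalysed hydrogenation, are kept.

Step 4
Reactants: 5 1-[2-(4-benzyloxyphenyl)ethyl]-3-bromo-5-methoxybenzene; 6 methyl 3-(4-hydroxyphenyl)propanoate (methyl phloretate)
Product: 7 methyl 3-[4-(3-{2-[4-(benzyloxy)phenyl]ethyl}-5-methoxyphenoxy)phenyl]propanoate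
Conditions: CuI (10 mol %), N,N-dimethylglycine hydrochloride (30 mol %), Cs2CO3 (2 equiv), dry 1,4-dioxane, 100 °C, argon
Reagents that add atoms: none
Why: Ligand-accelerated Ullmann diaryl ether synthesis, in which the amino acid ligand lets monovalent copper couple an electronically neutral, unhindered aryl bromide with a phenoxide at a temperature that the methyl ester tolerates in a dry medium.

Step 5
Reactants: 7 methyl 3-[4-(3-{2-[4-(benzyloxy)phenyl]ethyl}-5-methoxyphenoxy)phenyl]propanoate
Product: 8 3-[4-(3-{2-[4-(benzyloxy)phenyl]ethyl}-5-methoxyphenoxy)phenyl]propanal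
Conditions: i-Bu2AlH (DIBAL-H, 1.1 equiv), CH2Cl2, −78 °C; then MeOH, aq potassium sodium tartrate
Reagents that add atoms: none
Why: Partial ester reduction, in which the tetrahedral aluminium hemiacetal persists at −78 °C and collapses to the aldehyde only on quenching, while all ether linkages are inert.

Step 6
Reactants: 8 3-[4-(3-{2-[4-(benzyloxy)phenyl]ethyl}-5-methoxyphenoxy)phenyl]propanal
Product: 9 1-{2-[4-(benzyloxy)phenyl]ethyl}-3-[4-(4,4-dibromobut-3-en-1-yl)phenoxy]-5-methoxybenzene
Conditions: CBr4 (2 equiv), PPh3 (4 equiv), CH2Cl2, 0 °C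
Reagents that add atoms: carbon tetrabromide, BrC(Br)(Br)Br
Why: First stage of the Corey–Fuchs homologation, a Wittig-type olefination of an unhindered aliphatic aldehyde by the dibromomethylene ylide under neutral conditions that avoid aldol side reactions.

Step 7
Reactants: 9 1-{2-[4-(benzyloxy)phenyl]ethyl}-3-[4-(4,4-dibromobut-3-en-1-yl)phenoxy]-5-methoxybenzene
Product: 11 benzyl 5-[4-(3-{2-[4-(benzyloxy)phenyl]ethyl}-5-methoxyphenoxy)phenyl]pent-2-ynoate, via lithium acetylide 10 (not isolated)
Conditions: n-BuLi (2.1 equiv), THF, −78 °C; then ClCO2Bn (1.5 equiv), −78 to 0 °C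
Reagents that add atoms: benzyl chloroformate, O=C(Cl)OCc1ccccc1
Why: Second stage of the Corey–Fuchs homologation, in which bromine–lithium exchange, α-elimination with 1,2-hydrogen shift and deprotonation give acetylide 10, which is C-acylated by the chloroformate faster than n-BuLi can touch the benzylic or aryl C–H bonds at −78 °C.

Step 8
Reactants: 12 methyl (E)-3-methoxybut-2-enoate
Product: 14 1,3-dimethoxy-1-(trimethylsilyloxy)buta-1,3-diene (Brassard diene), via lithium dienolate 13 (not isolated)
Conditions: LiN(i-Pr)2 (LDA, 1.1 equiv), THF, −78 °C; then Me3SiCl, −78 °C to rt; non-aqueous work-up, distillation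
Reagents that add atoms: chlorotrimethylsilane, C[Si](C)(C)Cl
Why: γ-Deprotonation of the vinylogous carbonate by LDA and O-silylation of the extended enolate by the hard silicon electrophile, which is the standard preparation of this diene.

Step 9
Reactants: 11 benzyl 5-[4-(3-{2-[4-(benzyloxy)phenyl]ethyl}-5-methoxyphenoxy)phenyl]pent-2-ynoate; 14 1,3-dimethoxy-1-(trimethylsilyloxy)buta-1,3-diene
Product: 17 benzyl 2-hydroxy-4-methoxy-6-{2-[4-(3-{2-[4-(benzyloxy)phenyl]ethyl}-5-methoxyphenoxy)phenyl]ethyl}benzoate, via cyclohexadiene adduct 15 (not isolated), via aryl silyl ether 16 (not isolated)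
Conditions: 14 (4 equiv, in portions), neat or concentrated in toluene, sealed tube, 145 °C, argon; then 1 M aq HCl, THF, rt
Reagents that add atoms: none
Why: Diene 14 is polarised by its three oxygen donors so that its terminal CH2 is the nucleophilic end, and ynoate 11 is electrophilic at the alkyne carbon β to the ester; heating should therefore cause a concerted but strongly asynchronous [4+2] cycloaddition in which CH2 bonds to the β carbon (ring D C5–C6) and the ketene acetal carbon bonds to the α carbon (C1–C2), giving cyclohexa-1,4-diene 15. The closest known reaction type is this same one, the Diels–Alder/aromatisation of Brassard-type 1,1,3-trioxygenated butadienes with acetylenic esters to 4-alkoxysalicylates. Ring D is closed by an intermolecular two-bond cycloaddition (four diene carbons plus two alkyne carbons), so no separate cyclisation mode has to be controlled. The mixed ketal carbon of 15 is the only stereocentre formed; it is racemic and disappears when methanol is lost by 1,4-elimination (C2–OMe, C5–H) to give aryl silyl ether 16, whose O–Si bond is then cleaved by dilute acid to the phenol that is hydrogen-bonded to the ester carbonyl. The step needs regioselectivity, which the matched donor/acceptor polarisation of the two partners secures and which places OH at C2 next to the ester, OMe at C4 and the arylethyl chain at C6, and it needs loss of methanol rather than silanol from the ketal carbon, which is the usual course for this diene class. The arenes, both ether bridges and the benzyl groups are inert to heat in the absence of acid or base, and the portionwise excess of diene makes up for its thermal decay and for its consumption by the liberated methanol.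

Step 10
Reactants: 17 benzyl 2-hydroxy-4-methoxy-6-{2-[4-(3-{2-[4-(benzyloxy)phenyl]ethyl}-5-methoxyphenoxy)phenyl]ethyl}benzoate
Product: 18 2-hydroxy-6-{2-[4-(3-[2-(4-hydroxyphenyl)ethyl]-5-methoxyphenoxy)phenyl]ethyl}-4-methoxybenzoic acid (target, CNP0188714.0)
Conditions: H2 (1 atm), 10% Pd/C, EtOAc/MeOH, rt; filtration, evaporation below 30 °C
Reagents that add atoms: none
Why: Catalytic hydrogenolysis cleaves both benzylic C–O bonds (ester and aryl ether) at sites remote from the hindered carbonyl under neutral conditions, so the diaryl ether and methyl ethers remain and the sensitive salicylic acid is not exposed to heat, acid or base.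

## Compound list

1 | 4-(benzyloxy)benzyl chloride | ClCc1ccc(OCc2ccccc2)cc1 | starting material
2 | diethyl [4-(benzyloxy)benzyl]phosphonate | CCOP(=O)(Cc1ccc(OCc2ccccc2)cc1)OCC | intermediate
3 | 3-bromo-5-methoxybenzaldehyde | COc1cc(Br)cc(C=O)c1 | starting material
4 | (E)-1-[2-(4-benzyloxyphenyl)ethenyl]-3-bromo-5-methoxybenzene | COc1cc(Br)cc(/C=C/c2ccc(OCc3ccccc3)cc2)c1 | intermediate
5 | 1-[2-(4-benzyloxyphenyl)ethyl]-3-bromo-5-methoxybenzene | COc1cc(Br)cc(CCc2ccc(OCc3ccccc3)cc2)c1 | intermediate
6 | methyl 3-(4-hydroxyphenyl)propanoate (methyl phloretate) | COC(=O)CCc1ccc(O)cc1 | starting material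
7 | methyl 3-[4-(3-{2-[4-(benzyloxy)phenyl]ethyl}-5-methoxyphenoxy)phenyl]propanoate | COC(=O)CCc1ccc(Oc2cc(OC)cc(CCc3ccc(OCc4ccccc4)cc3)c2)cc1 | intermediate
8 | 3-[4-(3-{2-[4-(benzyloxy)phenyl]ethyl}-5-methoxyphenoxy)phenyl]propanal | O=CCCc1ccc(Oc2cc(OC)cc(CCc3ccc(OCc4ccccc4)cc3)c2)cc1 | intermediate
9 | 1-{2-[4-(benzyloxy)phenyl]ethyl}-3-[4-(4,4-dibromobut-3-en-1-yl)phenoxy]-5-methoxybenzene | BrC(Br)=CCCc1ccc(Oc2cc(OC)cc(CCc3ccc(OCc4ccccc4)cc3)c2)cc1 | intermediate
10 | lithium acetylide, {4-[4-(3-{2-[4-(benzyloxy)phenyl]ethyl}-5-methoxyphenoxy)phenyl]but-1-yn-1-yl}lithium | [Li]C#CCCc1ccc(Oc2cc(OC)cc(CCc3ccc(OCc4ccccc4)cc3)c2)cc1 | intermediate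
11 | benzyl 5-[4-(3-{2-[4-(benzyloxy)phenyl]ethyl}-5-methoxyphenoxy)phenyl]pent-2-ynoate | O=C(OCc1ccccc1)C#CCCc1ccc(Oc2cc(OC)cc(CCc3ccc(OCc4ccccc4)cc3)c2)cc1 | intermediate
12 | methyl (E)-3-methoxybut-2-enoate | CO/C(C)=C/C(=O)OC | starting material
13 | lithium dienolate of 12 (lithium 1,3-dimethoxybuta-1,3-dien-1-olate) | [Li]OC(OC)=CC(=C)OC | intermediate
14 | 1,3-dimethoxy-1-(trimethylsilyloxy)buta-1,3-diene (Brassard diene, ketene acetal geometry not defined) | C=C(OC)C=C(OC)O[Si](C)(C)C | intermediate
15 | benzyl 2-{2-[4-(3-{2-[4-(benzyloxy)phenyl]ethyl}-5-methoxyphenoxy)phenyl]ethyl}-4,6-dimethoxy-6-(trimethylsilyloxy)cyclohexa-1,4-diene-1-carboxylate (racemic) | O=C(OCc1ccccc1)C1=C(CCc2ccc(Oc3cc(OC)cc(CCc4ccc(OCc5ccccc5)cc4)c3)cc2)CC(OC)=CC1(OC)O[Si](C)(C)C | intermediate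
16 | benzyl 2-{2-[4-(3-{2-[4-(benzyloxy)phenyl]ethyl}-5-methoxyphenoxy)phenyl]ethyl}-4-methoxy-6-(trimethylsilyloxy)benzoate | O=C(OCc1ccccc1)c1c(O[Si](C)(C)C)cc(OC)cc1CCc1ccc(Oc2cc(OC)cc(CCc3ccc(OCc4ccccc4)cc3)c2)cc1 | intermediate
17 | benzyl 2-hydroxy-4-methoxy-6-{2-[4-(3-{2-[4-(benzyloxy)phenyl]ethyl}-5-methoxyphenoxy)phenyl]ethyl}benzoate | O=C(OCc1ccccc1)c1c(O)cc(OC)cc1CCc1ccc(Oc2cc(OC)cc(CCc3ccc(OCc4ccccc4)cc3)c2)cc1 | intermediate
18 | 2-hydroxy-6-{2-[4-(3-[2-(4-hydroxyphenyl)ethyl]-5-methoxyphenoxy)phenyl]ethyl}-4-methoxybenzoic acid | COc1cc(CCc2ccc(O)cc2)cc(Oc2ccc(CCc3cc(OC)cc(O)c3C(=O)O)cc2)c1 | target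

## Step count and risks

Total step count: 10.
Longest linear sequence: 9 (steps 1–7, 9 and 10). Step 8 is a one-step side branch.

**Step 9.** The β-alkyl ynoate is only a moderately reactive dienophile. Cycloaddition may be slower than decay of the diene by oxygen-to-carbon silyl migration or by protodesilylation with the liberated methanol. Part of the adduct may also aromatise by loss of silanol instead of methanol.
- The fallback replaces the alkyne by the isomeric allene, a more reactive dienophile made in a different way. It sets out from ester 7.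
- LiOH in THF/H2O should give the carboxylic acid F1. (COCl)2 with catalytic DMF in CH2Cl2 should then give the acid chloride F2.
- Slow addition of F2 to benzyl (triphenylphosphoranylidene)acetate and Et3N in CH2Cl2 at 0 °C should form the ketene F3. This is olefinated in the flask (ketene Wittig reaction) to the benzyl 5-arylpenta-2,3-dienoate F4.
- The α,β double bond of F4 should add diene 14 in toluene at 80–110 °C with the same orientation, giving the alkylidenecyclohexene adduct F5.
- Loss of methanol and migration of the exocyclic double bond into the ring lead to silyl ether 16. After the dilute acid work-up the route is rejoined at 17.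

**Step 4.** The coupling may stall or be accompanied by protodebromination of the bromide. The methyl ester may be partly hydrolysed by carbonate and adventitious water at 100 °C.
- The fallback reverses the role of the ring B partner and couples oxidatively at room temperature (Chan–Lam–Evans coupling). It sets out from bromide 5.
- n-BuLi in THF at −78 °C should give the aryllithium F6. B(OiPr)3 followed by aqueous HCl should then give the arylboronic acid F7.
- F7, phenol 6, Cu(OAc)2, pyridine and 4 Å molecular sieves in CH2Cl2 under air at rt should give the diaryl ether, which rejoins the route at 7.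

**Step 7.** Conversion of the dibromoalkene into the acetylide may be incomplete. The acylation may suffer from consumption of the chloroformate by residual n-BuLi, from further attack of acetylide on the ynoate, or from poor chloroformate quality.
- The fallback separates alkyne formation from carboxylation. It sets out from aldehyde 8.
- Dimethyl (1-diazo-2-oxopropyl)phosphonate with K2CO3 in MeOH at rt (Ohira–Bestmann homologation) should give the terminal alkyne F8.
- One equivalent of n-BuLi in THF at −78 °C regenerates acetylide 10. CO2 and acidic work-up should then give the ynoic acid F9.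
- O-Alkylation of F9 with BnBr and K2CO3 in DMF at rt rejoins the route at 11.

## Further compounds

F1 | step 9 | 3-[4-(3-{2-[4-(benzyloxy)phenyl]ethyl}-5-methoxyphenoxy)phenyl]propanoic acid | O=C(O)CCc1ccc(Oc2cc(OC)cc(CCc3ccc(OCc4ccccc4)cc3)c2)cc1
F2 | step 9 | 3-[4-(3-{2-[4-(benzyloxy)phenyl]ethyl}-5-methoxyphenoxy)phenyl]propanoyl chloride | O=C(Cl)CCc1ccc(Oc2cc(OC)cc(CCc3ccc(OCc4ccccc4)cc3)c2)cc1
F3 | step 9 | 3-[4-(3-{2-[4-(benzyloxy)phenyl]ethyl}-5-methoxyphenoxy)phenyl]prop-1-en-1-one (ketene) | O=C=CCc1ccc(Oc2cc(OC)cc(CCc3ccc(OCc4ccccc4)cc3)c2)cc1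
F4 | step 9 | benzyl 5-[4-(3-{2-[4-(benzyloxy)phenyl]ethyl}-5-methoxyphenoxy)phenyl]penta-2,3-dienoate (racemic allene) | O=C(OCc1ccccc1)C=C=CCc1ccc(Oc2cc(OC)cc(CCc3ccc(OCc4ccccc4)cc3)c2)cc1
F5 | step 9 | benzyl 6-{2-[4-(3-{2-[4-(benzyloxy)phenyl]ethyl}-5-methoxyphenoxy)phenyl]ethylidene}-2,4-dimethoxy-2-(trimethylsilyloxy)cyclohex-3-ene-1-carboxylate (stereoisomer mixture) | O=C(OCc1ccccc1)C1C(=CCc2ccc(Oc3cc(OC)cc(CCc4ccc(OCc5ccccc5)cc4)c3)cc2)CC(OC)=CC1(OC)O[Si](C)(C)C
F6 | step 4 | (3-{2-[4-(benzyloxy)phenyl]ethyl}-5-methoxyphenyl)lithium | [Li]c1cc(OC)cc(CCc2ccc(OCc3ccccc3)cc2)c1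
F7 | step 4 | (3-{2-[4-(benzyloxy)phenyl]ethyl}-5-methoxyphenyl)boronic acid | COc1cc(B(O)O)cc(CCc2ccc(OCc3ccccc3)cc2)c1
F8 | step 7 | 1-{2-[4-(benzyloxy)phenyl]ethyl}-3-[4-(but-3-yn-1-yl)phenoxy]-5-methoxybenzene | C#CCCc1ccc(Oc2cc(OC)cc(CCc3ccc(OCc4ccccc4)cc3)c2)cc1
F9 | step 7 | 5-[4-(3-{2-[4-(benzyloxy)phenyl]ethyl}-5-methoxyphenoxy)phenyl]pent-2-ynoic acid | O=C(O)C#CCCc1ccc(Oc2cc(OC)cc(CCc3ccc(OCc4ccccc4)cc3)c2)cc1
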